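# Proposed synthesis of (+)-4'-methoxyaquisinenone G

Numbering: unprimed locants refer to the tetrahydrochromone half (chromone numbering, O1, C2–C4, C4a, C5–C8, C8a), primed locants to the flat 2-(2-phenylethyl)chromone half.

## Analysis of the target

The target joins two 2-(2-arylethyl)chromones. One is a 5,6,7,8-tetrahydrochromone carrying the 4-methoxyphenethyl group at C2. The other is a flat 6,7-dioxygenated chromone whose O7' is bonded to C5 and whose O6' is bonded to C7. These two ether bonds close a benzo-fused 1,4-dioxepine over C5–C6–C7, so the core is a bicyclo[4.3.1] system with C6 as the one-atom bridge.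

The carbocycle carries four contiguous stereocentres, (5R,6S,7R,8S). The aryl ether oxygens at C5 and C7 lie on one face, as the bridge demands. The hydroxyls at C6 and C8 lie on the other face, so every vicinal pair is trans.

The sensitive points are:
- the C5–OAr bond, which O1 can push out through C8a=C4a;
- the carbocycle itself, which is a few eliminations away from an aromatic chromone;
- the acidic CH2 next to C2 of each pyranone.

The difficulties are the absolute configuration of a ring with no carbon substituent to build from, the assignment of two similar phenolic oxygens to C5 and C7, and the avoidance of aromatisation.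

The route rests on one observation. C5, C6, C7 and C8 each carry exactly one oxygen, so the carbocycle is the benzo ring of a flat chromone raised by a cis-dihydroxylation across C5–C6 and an epoxidation across C7–C8. The trans relations at C5/C6 and C7/C8 are what two invertive substitutions on an all-cis diol epoxide would leave.

## Retrosynthetic reasoning

**C7–O6' bond (16 back to 15 and 14).** The last skeletal bond to be made is C7–O6'. Cutting it, with the C6 oxygen carried as a sulfate ester, leads from 16 through the bridged sulfate 15 to the epoxide 14, in which C7 and C8 share one oxygen on the face opposite the C5 aryl ether. The cut is placed here because the C7–O bond must be anti to the C8 hydroxyl and syn to the C5–O bond. A phenol already tethered at C5 can reach only C7, and only from that face. The forward reaction has to be a 7-exo epoxide opening at C7 rather than an 8-endo opening at C8.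

**C5–O7' bond (14 back to 8 and 13).** Cutting C5–O7' gives the cyclic sulfate 8 and the catechol chromone 13. C5 is the one carbon of the carbocycle whose substitution is assisted electronically, by O1 through C8a=C4a. In 8 the neighbouring C6 lies between two oxygenated carbons and is shut off. The cyclic sulfate makes the C5 oxygen a leaving group and keeps the C6 oxygen as a masked hydroxyl. Inversion at C5 turns the cis-diol relation into the trans relation of the target. The two phenols of 13 differ in acidity, since the 7'-hydroxyl is vinylogous to the C4' carbonyl. The monoanion therefore reacts through O7' and no protecting group is needed. Both halves are joined in one operation.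

**Cyclic sulfate and epoxide (8 back to 6 and 5).** The sulfate 8 comes from the diol 6 through the sulfite 7, and 6 comes from the dihydrodiol 5 by hydroxyl-directed epoxidation of C7=C8. Epoxidation is placed before sulfate formation for three reasons. The free hydroxyls are needed to steer the oxidant to their own face. Once C7=C8 is gone the ring is no longer one elimination away from an aromatic chromone. C6 is then no longer allylic, and no alkene is exposed to the oxidant that converts sulfite to sulfate.

**C5–O and C6–O bonds (5 back to 4).** This is the strategic cut. Removing both C–O bonds returns the flat, achiral chromone 4. All four stereocentres of the target then descend from the two set in this step, by substrate control. No chemical reagent adds two oxygens across one bond of a benzo ring; an arene dioxygenase does. The forward step must select C5–C6 and the (5S,6R) face. That face is not the one these enzymes usually choose at the carbon next to a ring fusion, so the step depends on finding a suitable variant.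

**Pyranone of 4 (4 back to 1 and 2).** Cutting O1–C2 and C2–C3 gives the diketone 3, and a Claisen disconnection of 3 gives the acetophenone 1 and the ester 2. This is the standard chromone construction and reaches the enzyme substrate in one operation.

**Catechol chromone (13 back to 9 and 11).** The same two cuts lead from 13 through the diketone 12 to the protected acetophenone 10 and the ester 11, and 10 comes from the triol 9. The two phenols that end as the catechol are masked as acetals that fall off in the acid used for ring closure.

## Alternatives that were turned down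

**Alternative 1:** bridging oxa-Michael closure on a carbohydrate-derived cyclohexenone.
- Disconnection: the pyranone is removed to a C8a ketone, and the C5–O7' bond is cut as a conjugate addition.
- Forward key step: in the cyclohexenone A2 (ketone at C8a, alkene C4a=C5, C7 already bonded to O6'), the free 7'-phenol adds to C5 and closes the dioxepine, giving the bridged ketone A1.
- For it: every reaction type is known. The configuration at C6, C7 and C8 comes from the chiral pool, and the tether allows C5 to close only cis to C7. On certainty of absolute configuration it is stronger than the chosen route.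
- Against it: A1 is a β-aryloxy ketone, so the closure is reversible. The later enolisation towards C4a, needed to build the pyranone, invites loss of the C5 aryloxide. The carbocycle needs a long sequence of sugar manipulations, an intermolecular aryl ether formation on a hindered cyclitol, and two silyl ethers, and the pyranone still has to be made afterwards. The count is well above fifteen operations.
- Comparison: the chosen route offers a five-step longest linear sequence and no protecting group on the carbocycle. It forms the C5–O bond when no carbonyl is β to it.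

**Alternative 2:** amine-catalysed dynamic aldol closing the carbocycle.
- Disconnection: the C7–C8 bond.
- Forward key step: in the keto aldehyde A4 (benzodioxepinone with the ketone at C6, the pyranone on C5 and a formyl group on C8a), a chiral secondary amine forms the enamine towards C7. The enamine adds to the aldehyde (6-enolexo), while the labile C5 centre equilibrates, giving the bridged ketone A3.
- For it: it is convergent and makes the carbocycle and three stereocentres in one catalytic step. If it worked, the step count would be close to that of the chosen route.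
- Against it: the amine must choose between two α-carbons, and enolisation towards C5 is conjugated with the pyranone and likely preferred. The formyl group on an electron-poor pyranone will bind the amine unproductively. The product is a β-hydroxy ketone that can dehydrate and then aromatise. Three centres must be set through a bridged transition state whose facial preference cannot be predicted, and a C6 ketone reduction with its own facial problem follows.
- Comparison: both routes carry an unproven key step. The chosen one asks only for one site and one face from a catalyst class known to deliver exactly that on related arenes, and everything after it is substrate-controlled.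

**Alternative 3:** acylketene annulation of the pyranone onto the bridged ketone.
- Disconnection: the C4–C4a and O1–C8a bonds.
- Forward key step: the enol silane A6 of the bridged ketone A1 combines with the acylketene A8, released thermally from the dioxinone A7, in a [4+2] sense. Loss of silanol gives the bis-silyl ether A5 of the target, and desilylation finishes the synthesis.
- For it: the sensitive pyranone is attached last, and the reaction type is known for simple ketone enol ethers. On the pyranone construction alone it is as good as the Claisen route.
- Against it: it presupposes A1 and so inherits the length of Alternative 1. A6 must be formed towards C4a with an aryloxide leaving group on the adjacent C5. The annulation needs about 100 °C on a hindered bridged system.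
- Comparison: the chosen route has the pyranone in place from the first step, made on an achiral arene, and spends its steps on the stereocentres only.

Key step: step 2

## Route

Assumption: a dioxygenase variant that accepts 4 and attacks C5–C6 from the face giving (5S,6R) is taken to be obtainable by screening and active-site engineering; the steps after step 2 do not depend on how 5 is obtained.

Step 1
Reactants: 1 1-(2-hydroxyphenyl)ethanone; 2 methyl 3-(4-methoxyphenyl)propanoate
Product: 4 2-[2-(4-methoxyphenyl)ethyl]chromen-4-one, via diketone 3 (not isolated)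
Conditions: NaH (3.5 equiv), THF, reflux; aq. HCl quench; crude 3, conc. HCl (cat.), MeOH, 65 °C
Reagents that add atoms: none
Why: Crossed Claisen condensation: the dianion of 1 (phenoxide and methyl ketone enolate) is acylated by ester 2, and formation of the diketonate drives the equilibrium. Acid then closes the hemiketal and dehydrates it to the γ-pyranone (chromone cyclodehydration); the aryl methyl ether and the CH2CH2 link are inert to both stages.

Step 2
Reactants: 4 2-[2-(4-methoxyphenyl)ethyl]chromen-4-one
Product: 5 (5S,6R)-5,6-dihydroxy-2-[2-(4-methoxyphenyl)ethyl]-5,6-dihydrochromen-4-one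
Conditions: resting E. coli cells producing a Rieske non-haem iron arene dioxygenase of the naphthalene dioxygenase family (variant chosen by screening) with its reductase and ferredoxin, glucose, air, phosphate buffer pH 7.2, 30 °C; EtOAc extraction at pH 8, below 10 °C
Reagents that add atoms: dioxygen, O=O
Why: Proposed new method: In these enzymes electrons from NADH pass through the reductase, the ferredoxin and the [2Fe–2S] Rieske cluster to a mononuclear non-haem iron held by two histidines and one aspartate; O2 binds side-on to the divalent iron next to the arene and, at the trivalent-iron (hydro)peroxo level, both oxygen atoms are handed to one face of one C=C bond, so the diol must be cis. The closest known reactions are the oxidation of naphthalene to its (1R,2S)-cis-1,2-dihydrodiol by naphthalene dioxygenase and the carbocyclic-ring cis-dihydroxylation of quinoline, benzofuran and benzothiophene by toluene dioxygenase; the chromone benzo ring is of the same size and has the same styrene-like bonds, but has not been shown as a substrate. No ring is closed. The two new stereocentres C5 and C6 are set together by the protein: their cis relation by the single iron-bound O2, their absolute sense by the in-plane orientation in which the pocket holds the flat substrate. Three selectivities are needed: attack on C5–C6 and not on C7–C8, the anisyl ring, the benzylic CH2 groups or the O-methyl group; the (5S,6R) face; and release of the diol before it dehydrates. The electron-poor pyranone C2=C3 bond is not a dioxygenase substrate, and the long arylethyl arm must lie along the substrate channel, which limits the ways the benzo ring can sit over the iron. The required sense is opposite to the one that naphthalene-type binding gives at the carbon next to the ring fusion, so it must be found among variants at pocket residues such as Phe-352 of the alpha subunit, where substitutions are known to change both site and sense of attack on larger arenes, with chiral HPLC as the assay. Work-up stays at pH 7–8 in the cold because acid converts 5 into 5- or 6-hydroxychromones.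

Step 3
Reactants: 5 (5S,6R)-5,6-dihydroxy-2-[2-(4-methoxyphenyl)ethyl]-5,6-dihydrochromen-4-one
Product: 6 (5S,6S,7S,8S)-7,8-epoxy-5,6-dihydroxy-2-[2-(4-methoxyphenyl)ethyl]-5,6,7,8-tetrahydrochromen-4-one
Conditions: mCPBA (1.2 equiv), CH2Cl2/aq. phosphate buffer (pH 8), 0 °C
Reagents that add atoms: 3-chloroperoxybenzoic acid (mCPBA), OOC(=O)c1cccc(Cl)c1
Why: Henbest-type hydroxyl-directed epoxidation: the allylic C6 hydroxyl, helped by the C5 hydroxyl on the same face, hydrogen-bonds the peracid and delivers oxygen to its own face of C7=C8, which sets C7 and C8 and gives the all-cis diol epoxide. C7=C8 is the only alkene nucleophilic enough for a peracid, the pyranone C2=C3 bond being a vinylogous ester. The buffer keeps the acid by-product from dehydrating the dihydrodiol.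

Step 4
Reactants: 6 (5S,6S,7S,8S)-7,8-epoxy-5,6-dihydroxy-2-[2-(4-methoxyphenyl)ethyl]-5,6,7,8-tetrahydrochromen-4-one
Product: 8 (5S,6R,7R,8S)-7,8-epoxy-2-[2-(4-methoxyphenyl)ethyl]-5,6-(sulfonyldioxy)-5,6,7,8-tetrahydrochromen-4-one, via cyclic sulfite 7 (not isolated)
Conditions: SOCl2 (1.2 equiv), Et3N (2.5 equiv), CH2Cl2, 0 °C; then RuCl3·xH2O (1 mol %), NaIO4 (1.5 equiv), MeCN/H2O, 0 °C, 15 min
Reagents that add atoms: thionyl chloride, O=S(Cl)Cl; sodium periodate, [Na+].[O-]I(=O)(=O)=O
Why: Two-stage cyclic sulfate synthesis: the cis-1,2-diol closes the five-membered sulfite, and catalytic RuO4 oxidises sulfur only. No C–O bond is touched, so all four stereocentres are kept (the changed descriptors at C6 and C7 reflect priorities only). With C7=C8 already epoxidised no alkene is left for RuO4, and the short contact at 0 °C spares the anisyl ring.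

Step 5
Reactants: 9 1-(2,4,5-trihydroxyphenyl)ethanone
Product: 10 1-[2-hydroxy-4,5-bis(methoxymethoxy)phenyl]ethanone
Conditions: MOMCl (2.2 equiv), iPr2NEt (3 equiv), CH2Cl2, 0 °C to rt, under N2
Reagents that add atoms: chloromethyl methyl ether, COCCl
Why: O-Alkylation of the two free phenols as methoxymethyl acetals. The 2-hydroxyl is held in a hydrogen bond to the acetyl carbonyl and stays free for the later ring closure.

Step 6
Reactants: 10 1-[2-hydroxy-4,5-bis(methoxymethoxy)phenyl]ethanone; 11 ethyl 3-phenylpropanoate
Product: 13 6,7-dihydroxy-2-(2-phenylethyl)chromen-4-one, via diketone 12 (not isolated)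
Conditions: NaH (4 equiv), THF, reflux; aq. HCl quench; crude 12, conc. HCl, MeOH, 65 °C
Reagents that add atoms: none
Why: The same Claisen condensation and acid cyclodehydration as in step 1. The methanolic acid also cleaves both methoxymethyl acetals, so the catechol is unmasked in the ring-closing operation.

Step 7
Reactants: 8 (5S,6R,7R,8S)-7,8-epoxy-2-[2-(4-methoxyphenyl)ethyl]-5,6-(sulfonyldioxy)-5,6,7,8-tetrahydrochromen-4-one; 13 6,7-dihydroxy-2-(2-phenylethyl)chromen-4-one
Product: 16 (+)-4'-methoxyaquisinenone G, via aryl ether sulfate 14 (not isolated), via bridged sulfate 15 (not isolated)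
Conditions: 13 (1.05 equiv), KOtBu (1.0 equiv), degassed DMF, 0 °C, then 8, 0 °C to rt; K2CO3 (2 equiv), 50 °C; then H2SO4 (cat.), H2O (2 equiv), THF, rt
Reagents that add atoms: none
Why: The monoanion of 13 is the 7'-phenoxide (the 7'-hydroxyl is vinylogous to the C4' carbonyl and the more acidic) and opens the cyclic sulfate by SN2 at C5 with inversion; C5 is assisted by O1 through C8a=C4a, whereas C6 is flanked by two oxygenated carbons. Carbonate then frees the 6'-phenoxide, which opens the epoxide at C7 from the face opposite the epoxide oxygen (7-exo-tet, trans-diaxial, favoured over 8-endo attack at C8), setting C7 by inversion and leaving the C8 oxygen in place. Acid hydrolysis of the alkyl sulfate salt goes by S–O cleavage, so C6 keeps its configuration.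

## Compound list

1 | 1-(2-hydroxyphenyl)ethanone | CC(=O)c1ccccc1O | starting material
2 | methyl 3-(4-methoxyphenyl)propanoate | COC(=O)CCc1ccc(OC)cc1 | starting material
3 | 1-(2-hydroxyphenyl)-5-(4-methoxyphenyl)pentane-1,3-dione | COc1ccc(CCC(=O)CC(=O)c2ccccc2O)cc1 | intermediate
4 | 2-[2-(4-methoxyphenyl)ethyl]chromen-4-one | COc1ccc(CCc2cc(=O)c3ccccc3o2)cc1 | intermediate
5 | (5S,6R)-5,6-dihydroxy-2-[2-(4-methoxyphenyl)ethyl]-5,6-dihydrochromen-4-one (cis-diol) | COc1ccc(CCc2cc(=O)c3c(o2)C=C[C@@H](O)[C@H]3O)cc1 | intermediate
6 | (5S,6S,7S,8S)-7,8-epoxy-5,6-dihydroxy-2-[2-(4-methoxyphenyl)ethyl]-5,6,7,8-tetrahydrochromen-4-one (both hydroxyls and the epoxide oxygen on one face) | COc1ccc(CCc2cc(=O)c3c(o2)[C@H]4O[C@H]4[C@@H](O)[C@H]3O)cc1 | intermediate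
7 | (5S,6R,7R,8S)-7,8-epoxy-2-[2-(4-methoxyphenyl)ethyl]-5,6-(sulfinyldioxy)-5,6,7,8-tetrahydrochromen-4-one (cyclic sulfite of 6, both epimers at sulfur) | COc1ccc(CCc2cc(=O)c3c(o2)[C@H]4O[C@H]4[C@H]5OS(=O)O[C@@H]35)cc1 | intermediate
8 | (5S,6R,7R,8S)-7,8-epoxy-2-[2-(4-methoxyphenyl)ethyl]-5,6-(sulfonyldioxy)-5,6,7,8-tetrahydrochromen-4-one (cyclic sulfate of 6) | COc1ccc(CCc2cc(=O)c3c(o2)[C@H]4O[C@H]4[C@H]5OS(=O)(=O)O[C@@H]35)cc1 | intermediate
9 | 1-(2,4,5-trihydroxyphenyl)ethanone | CC(=O)c1cc(O)c(O)cc1O | starting material
10 | 1-[2-hydroxy-4,5-bis(methoxymethoxy)phenyl]ethanone | CC(=O)c1cc(OCOC)c(OCOC)cc1O | intermediate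
11 | ethyl 3-phenylpropanoate | CCOC(=O)CCc1ccccc1 | starting material
12 | 1-[2-hydroxy-4,5-bis(methoxymethoxy)phenyl]-5-phenylpentane-1,3-dione | COCOc1cc(O)c(C(=O)CC(=O)CCc2ccccc2)cc1OCOC | intermediate
13 | 6,7-dihydroxy-2-(2-phenylethyl)chromen-4-one | O=c1cc(CCc2ccccc2)oc2cc(O)c(O)cc12 | intermediate
14 | potassium (5R,6S,7R,8S)-7,8-epoxy-5-{[6-hydroxy-4-oxo-2-(2-phenylethyl)chromen-7-yl]oxy}-2-[2-(4-methoxyphenyl)ethyl]-4-oxo-5,6,7,8-tetrahydrochromen-6-yl sulfate (C5 ether anti, sulfate and epoxide syn to each other) | COc1ccc(CCc2cc(=O)c3c(o2)[C@H]4O[C@H]4[C@@H](OS(=O)(=O)[O-])[C@@H]3Oc3cc4oc(CCc5ccccc5)cc(=O)c4cc3O)cc1.[K+] | intermediate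
15 | potassium salt of the C6 sulfate monoester of 16, (5R,6S,7S,8S) (C5 and C7 ether oxygens on one face, C6 sulfate and C8 hydroxyl on the other) | COc1ccc(CCc2cc(=O)c3c(o2)[C@@H](O)[C@@H]2Oc4cc5c(=O)cc(CCc6ccccc6)oc5cc4O[C@H]3[C@@H]2OS(=O)(=O)[O-])cc1.[K+] | intermediate
16 | (+)-4'-methoxyaquisinenone G, the (5R,6S,7R,8S)-6,8-dihydroxy-2-[2-(4-methoxyphenyl)ethyl]-5,6,7,8-tetrahydrochromen-4-one bridged from C5 to O7' and from C7 to O6' of 2-(2-phenylethyl)chromen-4-one | COc1ccc(CCc2cc(=O)c3c(o2)[C@@H](O)[C@@H]2Oc4cc5c(=O)cc(CCc6ccccc6)oc5cc4O[C@H]3[C@@H]2O)cc1 | target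

## Step count and least certain steps

Total: 7 steps. Longest linear sequence: 5 steps (steps 1, 2, 3, 4, 7); the catechol partner 13 takes 2 steps (5, 6).

**Step 2 (key step, proposed new method).**
- What may go wrong: no turnover because the long substrate is not taken up or does not fit; oxidation at the wrong place (C7–C8, the anisyl ring, a benzylic CH2, O-demethylation); delivery of oxygen to the wrong face, since the wanted sense is not the usual one at a carbon next to a ring fusion; dehydration of the diol during isolation.
- Fallback with known chemistry, setting out from 2 and returning at 5: the pyranone is annulated onto a carbocycle that already carries the cis-diol, and a dioxygenase product is used only where its sense is established.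
  - Saponification of 2 (LiOH, THF/H2O) gives 3-(4-methoxyphenyl)propanoic acid F1. Condensation with Meldrum's acid (DCC, DMAP, CH2Cl2) gives the acyl Meldrum's acid F2.
  - In parallel, commercial (1S,2S)-3-bromocyclohexa-3,5-diene-1,2-diol F3 is converted into its acetonide F4 (2,2-dimethoxypropane, TsOH cat.).
  - NBS in aqueous DME gives the bromohydrin F5 (bromonium ion anti to the acetonide, water at the allylic carbon).
  - Bu3SnH and AIBN in toluene at 90 °C reduce both C–Br bonds to give the allylic alcohol (1R,4R,5S)-4,5-(isopropylidenedioxy)cyclohex-2-en-1-ol F6.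
  - MnO2 in CH2Cl2 gives the enone (4R,5S)-4,5-(isopropylidenedioxy)cyclohex-2-en-1-one F7.
  - Kinetic enolisation towards the CH2 group with in-situ trapping (LDA, Me3SiCl, THF, −78 °C) gives the 2-silyloxydiene F8.
  - Heating F2 with F8 in toluene at 100 °C releases the acylketene, which adds across the silyl enol ether bond in a hetero-[4+2] sense. Loss of silanol on mild acid treatment gives the acetonide F9 of 5.
  - Aqueous acetic acid at room temperature then frees 5.

**Step 7.**
- What may go wrong: attack through the wrong phenolic oxygen; intermolecular opening of the epoxide at C8 instead of the sulfate at C5; 8-endo instead of 7-exo closure; elimination towards an aromatic ring under base.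
- Fallback, setting out from 13 and 8 and returning at 15: the phenols are differentiated first.
  - The more acidic 7-hydroxyl of 13 is capped (MOMCl, iPr2NEt) to give 6-hydroxy-7-(methoxymethoxy)-2-(2-phenylethyl)chromen-4-one F10, whose regiochemistry can be proved at this simple stage.
  - Allylation (allyl bromide, K2CO3, DMF) gives 7-(methoxymethoxy)-2-(2-phenylethyl)-6-(prop-2-enyloxy)chromen-4-one F11.
  - Methanolic HCl gives 7-hydroxy-2-(2-phenylethyl)-6-(prop-2-enyloxy)chromen-4-one F12.
  - Its only phenoxide (K2CO3, DMF) opens 8 at C5 to the allyl-protected sulfate salt F13.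
  - Pd(PPh3)4 (cat.) with K2CO3 in MeOH removes the allyl group, and the phenoxide set free closes onto C7 in the same medium to give 15, which is hydrolysed as in step 7.

**Step 3.**
- What may go wrong: poor facial selectivity if hydrogen-bond delivery does not outweigh the steric preference for the open face; acid-induced dehydration of the dihydrodiol.
- Fallback, setting out from 5 and returning at 6: the face is set by steric approach and anti opening instead of hydrogen bonding.
  - Acetylation (Ac2O, pyridine, 0 °C) gives the diacetate F14.
  - NBS in aqueous THF forms the bromonium ion on the face away from the acetoxy groups, and oxygen enters at C7 from their face, giving the bromohydrin F15.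
  - K2CO3 in MeOH closes the epoxide by backside displacement of bromide and removes both acetates, giving 6.

**Step 4.**
- What may go wrong: ionisation or hydrolysis of the activated C5–O bond of the sulfite or sulfate in the aqueous oxidation; opening of the epoxide by chloride; over-oxidation of the anisyl ring.
- Fallback, setting out from 6 and 13 and returning at 16: no sulfur intermediate is used.
  - Mitsunobu etherification (PPh3, DIAD, THF, 0 °C) of 6 with 13, in which the acidic 7'-hydroxyl is the pronucleophile and the activated C5 hydroxyl is displaced with inversion, gives the neutral ether F16 with the C6 hydroxyl free.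
  - K2CO3 in DMF at 50 °C then closes the dioxepine by the same epoxide opening and gives 16.

## Further compounds

F1 | step 2 | 3-(4-methoxyphenyl)propanoic acid | COc1ccc(CCC(=O)O)cc1
F2 | step 2 | 5-[1-hydroxy-3-(4-methoxyphenyl)propylidene]-2,2-dimethyl-1,3-dioxane-4,6-dione | COc1ccc(CCC(O)=C2C(=O)OC(C)(C)OC2=O)cc1
F3 | step 2 | (1S,2S)-3-bromocyclohexa-3,5-diene-1,2-diol | O[C@H]1C=CC=C(Br)[C@H]1O
F4 | step 2 | (3aS,7aS)-4-bromo-2,2-dimethyl-3a,7a-dihydro-1,3-benzodioxole | BrC1=CC=C[C@@H]2OC(C)(C)O[C@H]12
F5 | step 2 | 4,7-dibromo-2,2-dimethyl-3a,6,7,7a-tetrahydro-1,3-benzodioxol-6-ol (6-hydroxyl syn and 7-bromine anti to the dioxolane oxygens) | BrC1=C[C@H](O)[C@@H](Br)[C@@H]2OC(C)(C)O[C@H]12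
F6 | step 2 | (1R,4R,5S)-4,5-(isopropylidenedioxy)cyclohex-2-en-1-ol | O[C@H]1C=C[C@H]2OC(C)(C)O[C@H]2C1
F7 | step 2 | (4R,5S)-4,5-(isopropylidenedioxy)cyclohex-2-en-1-one | O=C1C=C[C@H]2OC(C)(C)O[C@H]2C1
F8 | step 2 | trimethylsilyl dienol ether of F7 (1-silyloxy-1,3-diene, acetonide carbons unchanged) | C[Si](C)(C)OC1=C[C@@H]2OC(C)(C)O[C@@H]2C=C1
F9 | step 2 | (5S,6R)-5,6-(isopropylidenedioxy)-2-[2-(4-methoxyphenyl)ethyl]-5,6-dihydrochromen-4-one | COc1ccc(CCc2cc(=O)c3c(o2)C=C[C@H]4OC(C)(C)O[C@@H]34)cc1
F10 | step 7 | 6-hydroxy-7-(methoxymethoxy)-2-(2-phenylethyl)chromen-4-one | COCOc1cc2oc(CCc3ccccc3)cc(=O)c2cc1O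
F11 | step 7 | 7-(methoxymethoxy)-2-(2-phenylethyl)-6-(prop-2-enyloxy)chromen-4-one | COCOc1cc2oc(CCc3ccccc3)cc(=O)c2cc1OCC=C
F12 | step 7 | 7-hydroxy-2-(2-phenylethyl)-6-(prop-2-enyloxy)chromen-4-one | C=CCOc1cc2c(=O)cc(CCc3ccccc3)oc2cc1O
F13 | step 7 | potassium salt of the 6'-O-allyl ether of 14 | COc1ccc(CCc2cc(=O)c3c(o2)[C@H]4O[C@H]4[C@@H](OS(=O)(=O)[O-])[C@@H]3Oc3cc4oc(CCc5ccccc5)cc(=O)c4cc3OCC=C)cc1.[K+]
F14 | step 3 | (5S,6R)-5,6-diacetoxy-2-[2-(4-methoxyphenyl)ethyl]-5,6-dihydrochromen-4-one | COc1ccc(CCc2cc(=O)c3c(o2)C=C[C@@H](OC(C)=O)[C@H]3OC(C)=O)cc1
F15 | step 3 | 5,6-diacetoxy-8-bromo-7-hydroxy-2-[2-(4-methoxyphenyl)ethyl]-5,6,7,8-tetrahydrochromen-4-one (7-hydroxyl syn and 8-bromine anti to the acetoxy groups) | COc1ccc(CCc2cc(=O)c3c(o2)[C@H](Br)[C@@H](O)[C@@H](OC(C)=O)[C@H]3OC(C)=O)cc1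
F16 | step 4 | (5R,6S,7S,8S)-7,8-epoxy-6-hydroxy-5-{[6-hydroxy-4-oxo-2-(2-phenylethyl)chromen-7-yl]oxy}-2-[2-(4-methoxyphenyl)ethyl]-5,6,7,8-tetrahydrochromen-4-one | COc1ccc(CCc2cc(=O)c3c(o2)[C@H]4O[C@H]4[C@@H](O)[C@@H]3Oc3cc4oc(CCc5ccccc5)cc(=O)c4cc3O)cc1
A1 | alternative 1 | bridged benzodioxepine C8a ketone with C4a as CH2 and the C6 and C8 hydroxyls as tert-butyldimethylsilyl ethers | O=C1C[C@H]2Oc3cc4oc(CCc5ccccc5)cc(=O)c4cc3O[C@H]([C@H]2O[Si](C)(C)C(C)(C)C)[C@@H]1O[Si](C)(C)C(C)(C)C
A2 | alternative 1 | cyclohexenone precursor of A1 (ketone C8a, alkene C4a=C5, C7 ether to C6', free 7'-hydroxyl, C6 and C8 silyl ethers) | O=C1C=C[C@H](O[Si](C)(C)C(C)(C)C)[C@@H](Oc2cc3c(=O)cc(CCc4ccccc4)oc3cc2O)[C@@H]1O[Si](C)(C)C(C)(C)C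
A3 | alternative 2 | bridged C6 ketone (6-oxo analogue of the target) | COc1ccc(CCc2cc(=O)c3c(o2)[C@@H](O)[C@@H]2Oc4cc5c(=O)cc(CCc6ccccc6)oc5cc4O[C@H]3C2=O)cc1
A4 | alternative 2 | benzodioxepinone keto aldehyde precursor of A3 (C5 configurationally labile) | COc1ccc(CCc2cc(=O)c(C3Oc4cc5oc(CCc6ccccc6)cc(=O)c5cc4OCC3=O)c(C=O)o2)cc1
A5 | alternative 3 | 6,8-bis(tert-butyldimethylsilyl) ether of the target | COc1ccc(CCc2cc(=O)c3c(o2)[C@@H](O[Si](C)(C)C(C)(C)C)[C@@H]2Oc4cc5c(=O)cc(CCc6ccccc6)oc5cc4O[C@H]3[C@@H]2O[Si](C)(C)C(C)(C)C)cc1
A6 | alternative 3 | trimethylsilyl enol ether (C8a=C4a) of A1 | C[Si](C)(C)OC1=C[C@H]2Oc3cc4oc(CCc5ccccc5)cc(=O)c4cc3O[C@H]([C@H]2O[Si](C)(C)C(C)(C)C)[C@@H]1O[Si](C)(C)C(C)(C)C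
A7 | alternative 3 | 6-[2-(4-methoxyphenyl)ethyl]-2,2-dimethyl-1,3-dioxin-4-one | COc1ccc(CCC2=CC(=O)OC(C)(C)O2)cc1
A8 | alternative 3 | 5-(4-methoxyphenyl)-3-oxopent-1-en-1-one (acylketene) | COc1ccc(CCC(=O)C=C=O)cc1
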